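## The problem

The target is a type B polyprenylated acylphloroglucinol: a bicyclo[3.3.1]nonane-2,4,9-trione whose C2–C3–C4 bridge is an enolised β-diketone carrying a 3,4-dihydroxybenzoyl group on C3. Ring A is C1–C5 with C9 and ring B is C5–C9 with C1; these locants are used for all bicyclic compounds below. Both bridgeheads are quaternary (C1 prenyl, C5 geranyl), and C1 is also bonded to the gem-dimethyl carbon C8, so the C1–C8 bond joins two fully substituted carbons and cannot be made by an ordinary alkylation. There are three stereocentres (C1, C5, C7), but the bridge ties C1 to C5. Only two things need control: the absolute configuration at C7, and the relation of the C7 prenyl group to the bridgeheads (equatorial on ring B, cis to the C5 geranyl group, anti to the C2–C4 bridge). C7 is the one centre that a catalyst can set on a simple precursor, and it can direct the construction of C5 if C5 is made while the two sit 1,3 to each other in a small ring. Four trisubstituted alkenes exclude hydrogenation, strong electrophiles and strong acid (acid cyclises them onto the enol oxygens). The β-triketone is open to retro-Claisen cleavage by hot nucleophilic base, and the catechol is oxidised in basic, aerated media. The feature that opens the structure is the chain C5–C6–C7–C8–C9 with C8 quaternary: closed by a C8–C9 bond it is a cyclopentanone with a single enolisable carbon, C5. A four-carbon acylating agent can then attach C4 to C5 and return its terminal carbon C1 to C9, after which C1 lies next to the C9 carbinol and a 1,2-shift of C8 from C9 to C1 forms the C1–C8 bond and opens the five-membered ring to ring B.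

## Retrosynthesis

**Unmasking and the C3 acyl group.** Target 26 is reached from its O2-methyl ether 25, and 25 from the bis-silyl ether 24. In 24 the bond from C3 to the aroyl carbon is cut, giving enol ether 19 and acid chloride 22, which comes from acid 20 through silyl ester 21. The aroyl group is put in last because the β-triketone and the catechol are the most fragile parts and would not survive the strong bases of the bridgehead chemistry. Precursor 19 lacks the aryl ketone and the catechol altogether. The forward step must metalate the vinylic C3–H, which is only clean once both bridgeheads are quaternary.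

**The C1 prenyl group.** In 19 the bond from C1 to its prenyl CH2 is cut, giving enol ether 16 and prenyl bromide 17. C1 rather than C5 is alkylated late because C1 is a methylene carbon until the ring expansion and becomes a bridgehead methine only then. The C5 substituent can go in much earlier by an ordinary enolate alkylation. The forward step needs a bridgehead carbanion at C1 formed in the presence of the C3–H and alkylated with retention.

**Ring expansion.** Enol ether 16 is the methyl ether of trione 15. In 15 the C1–C8 bond is cut and C8 is rejoined to C9, which becomes a carbinol; this is the retron of an oxidative 1,2-shift and leads to the cis-fused hydroxy dione 13. No intermolecular reaction could join quaternary C8 to a carbon flanked by two carbonyl groups, but as a migration within 13 the bond forms from the neighbouring atom. The precursor is a fused bicycle with no bridgehead. The forward step must make C1 the electrophilic terminus and must move C8 rather than C5.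

**Key disconnection.** In 13 the bonds C4–C5 and C1–C9 are cut. This removes C1–C4 as diketene 10 and leaves cyclopentanone 9. Cutting ring A elsewhere (C2–C3 with C3–C4, or C1–C2) would need separate carboxyl or acetonyl handles on neighbouring quaternary ring carbons. The chosen pair uses what the ketone already offers: its α-carbon as nucleophile, then its carbonyl carbon as electrophile. The precursor has one ring, and of its two stereocentres only the prenyl-bearing one matters. The forward reaction must acylate on carbon at a centre that becomes quaternary, on the face away from the prenyl group, and must close the aldol before the acetoacetyl group is lost.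

**The C5 geranyl group.** In 9 the bond from C5 to the geranyl CH2 is cut, giving ketone 6 and geranyl bromide 7. Ketone 6 has one enolisable carbon, so the alkylation has no regiochemical issue, and the configuration it creates is erased in the key step.

**The cyclopentanone.** The prenyl group of 6 is traced to the but-2-enyl group of 5 (one cross-metathesis) and that to the but-3-enyl group of 4 (one double-bond shift). In 4 the bond from the ring β-carbon to the side chain and the bond from the α-carbon to one methyl group are cut, giving enone 1 and Grignard reagent 2. A direct conjugate allylation would save a step, but allylmetal reagents add 1,2 under copper catalysis and no dependable enantioselective 1,4-allylation of this enone class exists; a homoallyl nucleophile is therefore used and the alkene is moved afterwards. This conjugate addition is the only step in which a reagent sets a stereocentre.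

## Roads not taken

**Alternative 1:** Ring A is cut at C2–C3 and C3–C4, so that C3 arrives with the aroyl group. Forward, the lithium enolate of the aryl methyl ketone A3 opens the bridged anhydride A2 (C2–C3). The freed carboxylate is then activated in the same flask as an acyl azolide and attacked by the diketonate carbon (C3–C4), giving the bis-silyl ether A1, one desilylation from the target.
- Merits: high convergence, no enol ether, no bridgehead lithiation, and the same product whichever anhydride carbonyl is attacked first.
- Weak points: A2 already holds all three stereocentres, both quaternary bridgeheads and the C1–C8 bond, so the core problem is only moved into its synthesis. Both anhydride carbonyls are neopentylic. The ring-opened intermediate is a β-keto carboxylate on a quaternary carbon and can decarboxylate. The second acylation must form a hindered triketone in competition with O-acylation to an enol lactone.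
- Comparison: with A2 in hand this end game would be shorter than the six steps the chosen plan needs after ring expansion. The chosen plan sets against this that it builds the bridged core in two steps (5 and 6) from a monocyclic ketone.

**Alternative 2:** Ring B is cut at C5–C6 and C1–C8. Forward, under a cinchoninium or cinchonidinium phase-transfer catalyst (the one that delivers the drawn configuration) and hydroxide, C5 of the monomethylated acylphloroglucinol A5 attacks the methylene of the acetoxy enal A6 with loss of acetate. C1 then adds to the gem-dimethyl terminus, giving the bicyclic vinylogous ester A4 with an exo C7 formyl group.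
- Merits: the best step economy of all four plans. The aromatic precursor carries ring A, the aroyl group and both bridgehead substituents, and one step builds ring B with both quaternary bridgeheads.
- Weak points: A5 has two different nucleophilic ring carbons. The first bond must form at the geranyl-bearing C5 and the Michael closure at C1 onto a β,β-disubstituted terminus; the reverse order puts the gem-dimethyl carbon next to the wrong bridgehead. The catalyst must distinguish the faces of a flat, delocalised anion over two successive C–C bond formations. The C7 formyl group of A4 is epimerisable and needs a one-carbon homologation and olefination to become prenyl, in the presence of the triketone system.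
- Comparison: on step count and on having the aroyl group in place from the start, this road is better. The chosen plan sets against it one early enantio-determining step on a simple enone with all later stereochemistry relayed by the substrate, a C7 prenyl group present from step 3, and an unambiguous position of the gem-dimethyl carbon.

**Alternative 3:** Ring B is cut at C5–C6 and C6–C7, with C6 supplied by formaldehyde A9. Forward, a diarylprolinol silyl ether catalyst condenses the pendant aldehyde of the achiral trione A8 with A9 to a 2-substituted acrolein. One of the two enantiotopic ring methylene carbons then adds to its methylene, giving the bicyclic trione A7 with an exo C7 formyl group and a hydrogen at C5.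
- Merits: an achiral precursor, a cheap catalyst, and all three stereocentres from one desymmetrising step.
- Weak points: A8 already contains the bond between quaternary C1 and quaternary C8, which no simple alkylation of a phloroglucinol provides. Its ring methylene groups are 1,3-dicarbonyl carbons and will condense with A9 themselves. After the key step, A7 still needs bridgehead geranylation at C5, homologation of the formyl group to prenyl, and C3 aroylation.
- Comparison: it matches the chosen plan in having a single stereo-defining event. It is longer after its key step, and that key step has no close precedent, whereas the chosen annulation and ring expansion are established reaction types.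

Key step: step 5

Assumption: ketone 9 is carried on as whatever C2 epimer mixture step 4 gives (the cis epimer is written), because step 5 erases this centre; β-dicarbonyl compounds are written as one tautomer.

## Route

Step 1
Reactants: 1 2-methylcyclopent-2-en-1-one; 2 but-3-en-1-ylmagnesium bromide
Product: 4 (3R)-3-(but-3-en-1-yl)-2,2-dimethylcyclopentan-1-one, via magnesium enolate 3 (not isolated)
Conditions: Cu(OTf)2 (3 mol %), chiral N-mesityl-N'-(1-hydroxy-4-methylpentan-2-yl)imidazolinium hexafluorophosphate (NHC precursor, 4 mol %, the antipode that gives the 3R adduct), Et2O, −30 °C, slow addition of 1; then MeI, DMPU, 0 °C → rt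
Reagents that add atoms: iodomethane, CI
Why: Copper-catalysed asymmetric conjugate addition of a Grignard reagent to an α-substituted cyclic enone with enolate trapping; the NHC–copper complex selects the enone face and so sets C3 (the later C7), and the regiodefined enolate 3 is methylated at its only carbon terminus to give the gem-dimethyl carbon.

Step 2
Reactants: 4 (3R)-3-(but-3-en-1-yl)-2,2-dimethylcyclopentan-1-one
Product: 5 (3S)-3-[(2E)-but-2-en-1-yl]-2,2-dimethylcyclopentan-1-one
Conditions: Pd(dba)2 (1 mol %), P(t-Bu)3 (1 mol %), i-PrCOCl (1 mol %), toluene, 80 °C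
Reagents that add atoms: none
Why: Palladium hydride-catalysed one-position alkene isomerisation; the terminal alkene inserts much faster than the internal product, so the shift should stop at the 2-alkene, and the E/Z composition is irrelevant because the next step cleaves this double bond.

Step 3
Reactants: 5 (3S)-3-[(2E)-but-2-en-1-yl]-2,2-dimethylcyclopentan-1-one
Product: 6 (3S)-2,2-dimethyl-3-(3-methylbut-2-en-1-yl)cyclopentan-1-one
Conditions: 2-methylbut-2-ene (excess), second-generation Grubbs catalyst (H2IMes)(PCy3)Cl2Ru=CHPh (3 mol %), CH2Cl2, 40 °C
Reagents that add atoms: 2-methylbut-2-ene, CC=C(C)C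
Why: Olefin cross-metathesis exchanges the ethylidene terminus for isopropylidene with loss of volatile but-2-ene; the trisubstituted product is inert to further metathesis and the stereocentre is not involved.

Step 4
Reactants: 6 (3S)-2,2-dimethyl-3-(3-methylbut-2-en-1-yl)cyclopentan-1-one; 7 geranyl bromide
Product: 9 (2S,4R)-2-[(2E)-3,7-dimethylocta-2,6-dien-1-yl]-5,5-dimethyl-4-(3-methylbut-2-en-1-yl)cyclopentan-1-one, via lithium enolate 8 (not isolated)
Conditions: LDA, THF, −78 °C; then 7, DMPU, −78 → 0 °C
Reagents that add atoms: none
Why: Enolate alkylation; the other α-carbon is quaternary, so only one enolate can form, and the primary allylic bromide reacts by SN2 at carbon; the configuration created here is erased in step 5.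

Step 5
Reactants: 9 (2S,4R)-2-geranyl-5,5-dimethyl-4-prenylcyclopentan-1-one; 10 diketene
Product: 13 (2R,3aR,7aR)-3a-geranyl-7a-hydroxy-1,1-dimethyl-2-prenyl-octahydroindene-4,6-dione (cis-fused; ring A on the cyclopentane, carbinol at C9), via lithium enolate 11 (not isolated), via acetoacetyl enolate 12 (not isolated)
Conditions: LiTMP (1.1 equiv), THF, −78 °C; 10 (1.2 equiv), −78 °C; LiTMP (1.3 equiv), −78 → −30 °C; cold dilute aq. HCl to pH 4
Reagents that add atoms: none
Why: LiTMP converts 9 into enolate 11, the only enolate possible because C8 is quaternary. C5 of 11 attacks the lactone carbonyl of diketene, and collapse of the tetrahedral intermediate opens the four-membered ring to give directly the terminal enolate 12 of the new acetoacetyl group (C4–C5 formed). The terminal carbon C1 of 12 then adds to the C9 ketone in a 6-(enolexo)-exo-trig aldol that closes ring A (C1–C9 formed); any material that has relaxed to the internal diketonate is returned to the reactive dianion by the second portion of LiTMP, and the product is held as its alkoxide–diketonate, which blocks retro-aldol. The closest known reaction type is the annulation of α-alkyl cyclopentanone enolates with diketene to fused hydroxy cyclohexane-1,3-diones. The C5 stereocentre is controlled by the C7 prenyl group, which sits 1,3 to C5 and sends the acylating agent to the opposite face, leaving geranyl cis to prenyl. The C9 carbinol is controlled by the tether, which can reach only the carbonyl face on its own side, so the fusion must be cis. The step needs C- over O-acylation and a clean facial choice at C5; the lithium enolate in THF at low temperature with a small, strained acyl donor favours the former and the prenyl group secures the latter. C7 is not α to a carbonyl group and cannot epimerise.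

Step 6
Reactants: 13 cis-fused hydroxy dione
Product: 15 (1R,5S,7R)-5-geranyl-8,8-dimethyl-7-prenylbicyclo[3.3.1]nonane-2,4,9-trione, via iodonium ylide 14 (not isolated)
Conditions: PhI(OAc)2 (1.2 equiv), KOH (3 equiv), MeOH, 0 °C; aq. NaH2PO4
Reagents that add atoms: none
Why: Hypervalent-iodine oxidative ring expansion (semipinacol-type 1,2-shift): the dione is activated as ylide 14, and through its enol form the C9 alkoxide pushes C8 from C9 to C1 with loss of iodobenzene, so the carbinol becomes the C9 ketone and the cyclopentane becomes ring B. C8 should migrate rather than C5 because it is the electron-richer carbon and its shift relieves the five-membered ring, whereas C5 carries the C4 carbonyl group; the C1 configuration is dictated by the bridged skeleton.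

Step 7
Reactants: 15 (1R,5S,7R)-5-geranyl-8,8-dimethyl-7-prenylbicyclo[3.3.1]nonane-2,4,9-trione
Product: 16 (1R,5S,7R)-5-geranyl-2-methoxy-8,8-dimethyl-7-prenylbicyclo[3.3.1]non-2-ene-4,9-dione
Conditions: HC(OMe)3, p-TsOH·H2O (5 mol %), MeOH, rt
Reagents that add atoms: trimethyl orthoformate, COC(OC)OC; methanol, CO
Why: Acid-catalysed enol ether formation of a cyclic 1,3-dione; methanol should add to the C2 carbonyl (tertiary neighbour C1) in preference to the C4 carbonyl (quaternary neighbour C5), which places the methoxy group on C2, and any C4 isomer can be hydrolysed back to 15.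

Step 8
Reactants: 16 (1R,5S,7R)-5-geranyl-2-methoxy-8,8-dimethyl-7-prenylbicyclo[3.3.1]non-2-ene-4,9-dione; 17 prenyl bromide
Product: 19 (1R,5S,7R)-5-geranyl-2-methoxy-8,8-dimethyl-1,7-diprenylbicyclo[3.3.1]non-2-ene-4,9-dione, via bridgehead organolithium 18 (not isolated)
Conditions: LDA (1.5 equiv), THF, −78 °C; then 17, −78 → −40 °C
Reagents that add atoms: none
Why: Bridgehead lithiation–alkylation of a bicyclo[3.3.1]nonanetrione enol ether; the C1–H is acidified inductively by the C9 carbonyl and the oxocarbenium-like C2, the bridgehead anion 18 cannot invert and is alkylated with retention, and the vinylic C3–H needs the more hindered amide base used in step 11.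

Step 9
Reactants: 20 3,4-dihydroxybenzoic acid
Product: 21 tert-butyldimethylsilyl 3,4-bis(tert-butyldimethylsilyloxy)benzoate
Conditions: TBSCl (3.5 equiv), imidazole, DMF, rt
Reagents that add atoms: tert-butyldimethylsilyl chloride, CC(C)(C)[Si](C)(C)Cl
Why: Silylation of both phenols and the carboxylic acid; the silyl ester is a neutral precursor of the acid chloride, and the aryl silyl ethers are removable by fluoride without acid or hydrogenation.

Step 10
Reactants: 21 tert-butyldimethylsilyl 3,4-bis(tert-butyldimethylsilyloxy)benzoate
Product: 22 3,4-bis(tert-butyldimethylsilyloxy)benzoyl chloride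
Conditions: (COCl)2, DMF (cat.), CH2Cl2, 0 °C → rt; used crude
Reagents that add atoms: oxalyl chloride, O=C(Cl)C(=O)Cl
Why: Silyl esters are converted into acid chlorides by oxalyl chloride with catalytic DMF (Vilsmeier-type activation) without free HCl, so the aryl silyl ethers should survive.

Step 11
Reactants: 19 (1R,5S,7R)-5-geranyl-2-methoxy-8,8-dimethyl-1,7-diprenylbicyclo[3.3.1]non-2-ene-4,9-dione; 22 3,4-bis(tert-butyldimethylsilyloxy)benzoyl chloride
Product: 24 (1R,5R,7R)-3-[3,4-bis(tert-butyldimethylsilyloxy)benzoyl]-5-geranyl-2-methoxy-8,8-dimethyl-1,7-diprenylbicyclo[3.3.1]non-2-ene-4,9-dione, via vinyllithium 23 (not isolated)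
Conditions: LiTMP (2 equiv), THF, −78 °C; then 22 (3 equiv), −78 → −30 °C
Reagents that add atoms: none
Why: α-Lithiation of a β-methoxy enone at the vinylic C3 by LiTMP, then acylation of vinyllithium 23 by the acid chloride; both bridgeheads are quaternary, so C3–H is the only acidic site, and no stereocentre is touched.

Step 12
Reactants: 24 bis-silyl ether
Product: 25 (1R,5R,7R)-3-(3,4-dihydroxybenzoyl)-5-geranyl-2-methoxy-8,8-dimethyl-1,7-diprenylbicyclo[3.3.1]non-2-ene-4,9-dione
Conditions: TBAF, AcOH (1:1), THF, 0 °C
Reagents that add atoms: none
Why: Fluoride cleavage of aryl silyl ethers, buffered with acetic acid so that no phenoxide adds to the electrophilic β-methoxy enedione and the alkenes meet no strong acid.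

Step 13
Reactants: 25 O2-methyl ether of the target
Product: 26 (1S,5S,7R)-3-(3,4-dihydroxybenzoyl)-5-geranyl-4-hydroxy-8,8-dimethyl-1,7-diprenylbicyclo[3.3.1]non-3-ene-2,9-dione (target)
Conditions: LiCl, DMSO, 120 °C, argon; work-up at pH 4–5
Reagents that add atoms: none
Why: Nucleophilic O-demethylation (SN2 attack of chloride on the methyl group of the acyl vinylogous ester, Krapcho-type conditions) releases the stabilised triketone enolate; the neutral medium spares alkenes, catechol and acyl groups.

## Compound list

Geranyl is (2E)-3,7-dimethylocta-2,6-dien-1-yl and prenyl is 3-methylbut-2-en-1-yl. CIP descriptors change along the series (for example at C5 between 19 and 24, and at C1 and C5 between 25 and 26) only because substituent priorities change; no centre is inverted after step 6.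

1 | 2-methylcyclopent-2-en-1-one | CC1=CCCC1=O | starting material
2 | but-3-en-1-ylmagnesium bromide | C=CCC[Mg]Br | starting material
3 | bromomagnesium (3R)-3-(but-3-en-1-yl)-2-methylcyclopent-1-en-1-olate (not isolated) | Br[Mg]OC1=C(C)[C@H](CCC=C)CC1 | intermediate
4 | (3R)-3-(but-3-en-1-yl)-2,2-dimethylcyclopentan-1-one | O=C1CC[C@@H](CCC=C)C1(C)C | intermediate
5 | (3S)-3-[(2E)-but-2-en-1-yl]-2,2-dimethylcyclopentan-1-one | O=C1CC[C@@H](C/C=C/C)C1(C)C | intermediate
6 | (3S)-2,2-dimethyl-3-(3-methylbut-2-en-1-yl)cyclopentan-1-one | O=C1CC[C@@H](CC=C(C)C)C1(C)C | intermediate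
7 | geranyl bromide, (2E)-1-bromo-3,7-dimethylocta-2,6-diene | CC(C)=CCC/C(C)=C/CBr | starting material
8 | lithium enolate of 6 (not isolated) | [Li]OC1=CC[C@@H](CC=C(C)C)C1(C)C | intermediate
9 | (2S,4R)-2-geranyl-5,5-dimethyl-4-prenylcyclopentan-1-one (2,4-cis) | CC(C)=CCC/C(C)=C/C[C@H]1C[C@@H](CC=C(C)C)C(C)(C)C1=O | intermediate
10 | diketene, 4-methylideneoxetan-2-one | C=C1CC(=O)O1 | starting material
11 | lithium enolate of 9 (not isolated) | [Li]OC1=C(C/C=C(\C)CCC=C(C)C)C[C@@H](CC=C(C)C)C1(C)C | intermediate
12 | terminal lithium enolate of 2-acetoacetyl-2-geranyl-5,5-dimethyl-4-prenylcyclopentan-1-one, acyl group trans to prenyl (not isolated) | CC(C)=CCC/C(C)=C/C[C@@]1(C(=O)CC(=C)O[Li])C[C@@H](CC=C(C)C)C(C)(C)C1=O | intermediate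
13 | (2R,3aR,7aR)-3a-geranyl-7a-hydroxy-1,1-dimethyl-2-prenyl-octahydroindene-4,6-dione (cis-fused) | CC(C)=CCC/C(C)=C/C[C@@]12C[C@@H](CC=C(C)C)C(C)(C)[C@]1(O)CC(=O)CC2=O | intermediate
14 | C3 phenyliodonium ylide of 13 (not isolated) | CC(C)=CCC/C(C)=C/C[C@@]12C[C@@H](CC=C(C)C)C(C)(C)[C@]1(O)CC(=O)[C-]([I+]c3ccccc3)C2=O | intermediate
15 | (1R,5S,7R)-5-geranyl-8,8-dimethyl-7-prenylbicyclo[3.3.1]nonane-2,4,9-trione (C1–H bridgehead, C7 prenyl exo) | CC(C)=CCC/C(C)=C/C[C@]12C[C@@H](CC=C(C)C)C(C)(C)[C@H](C(=O)CC1=O)C2=O | intermediate
16 | (1R,5S,7R)-5-geranyl-2-methoxy-8,8-dimethyl-7-prenylbicyclo[3.3.1]non-2-ene-4,9-dione | CC(C)=CCC/C(C)=C/C[C@]12C[C@@H](CC=C(C)C)C(C)(C)[C@H](C(OC)=CC1=O)C2=O | intermediate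
17 | prenyl bromide, 1-bromo-3-methylbut-2-ene | CC(C)=CCBr | starting material
18 | C1 bridgehead lithio derivative of 16 (not isolated) | CC(C)=CCC/C(C)=C/C[C@]12C[C@@H](CC=C(C)C)C(C)(C)[C@]([Li])(C(OC)=CC1=O)C2=O | intermediate
19 | (1R,5S,7R)-5-geranyl-2-methoxy-8,8-dimethyl-1,7-diprenylbicyclo[3.3.1]non-2-ene-4,9-dione | CC(C)=CCC/C(C)=C/C[C@]12C[C@@H](CC=C(C)C)C(C)(C)[C@](CC=C(C)C)(C(OC)=CC1=O)C2=O | intermediate
20 | 3,4-dihydroxybenzoic acid | O=C(O)c1ccc(O)c(O)c1 | starting material
21 | tert-butyldimethylsilyl 3,4-bis(tert-butyldimethylsilyloxy)benzoate | CC(C)(C)[Si](C)(C)OC(=O)c1ccc(O[Si](C)(C)C(C)(C)C)c(O[Si](C)(C)C(C)(C)C)c1 | intermediate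
22 | 3,4-bis(tert-butyldimethylsilyloxy)benzoyl chloride | O=C(Cl)c1ccc(O[Si](C)(C)C(C)(C)C)c(O[Si](C)(C)C(C)(C)C)c1 | intermediate
23 | C3 lithio derivative of 19 (not isolated) | CC(C)=CCC/C(C)=C/C[C@]12C[C@@H](CC=C(C)C)C(C)(C)[C@](CC=C(C)C)(C(OC)=C([Li])C1=O)C2=O | intermediate
24 | (1R,5R,7R)-3-[3,4-bis(tert-butyldimethylsilyloxy)benzoyl]-5-geranyl-2-methoxy-8,8-dimethyl-1,7-diprenylbicyclo[3.3.1]non-2-ene-4,9-dione | CC(C)=CCC/C(C)=C/C[C@]12C[C@@H](CC=C(C)C)C(C)(C)[C@](CC=C(C)C)(C(OC)=C(C(=O)c3ccc(O[Si](C)(C)C(C)(C)C)c(O[Si](C)(C)C(C)(C)C)c3)C1=O)C2=O | intermediate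
25 | (1R,5R,7R)-3-(3,4-dihydroxybenzoyl)-5-geranyl-2-methoxy-8,8-dimethyl-1,7-diprenylbicyclo[3.3.1]non-2-ene-4,9-dione | CC(C)=CCC/C(C)=C/C[C@]12C[C@@H](CC=C(C)C)C(C)(C)[C@](CC=C(C)C)(C(OC)=C(C(=O)c3ccc(O)c(O)c3)C1=O)C2=O | intermediate
26 | (1S,5S,7R)-3-(3,4-dihydroxybenzoyl)-5-geranyl-4-hydroxy-8,8-dimethyl-1,7-diprenylbicyclo[3.3.1]non-3-ene-2,9-dione | CC(C)=CCC/C(C)=C/C[C@]12C[C@@H](CC=C(C)C)C(C)(C)[C@](CC=C(C)C)(C(=O)C(C(=O)c3ccc(O)c(O)c3)=C1O)C2=O | target

## Step count and least certain steps

Total step count: 13. Longest linear sequence: 11 steps (steps 1–8 and 11–13, from 1 to 26); the acid chloride branch (steps 9 and 10) has two steps.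

**Step 5 (key step).** The most likely failures are acylation on oxygen at an enolate whose carbon terminus is already fully substituted, with later loss of the acetoacetyl unit, and a weak facial preference because the directing prenyl group is two atoms away. The fallback sets out from 9 and returns at 13; it separates the two bond formations and uses an aldehyde, which can react only at carbon. 2-(2-Methyl-1,3-dioxolan-2-yl)acetaldehyde F1 is made by i-Bu2AlH reduction of commercial ethyl 2-(2-methyl-1,3-dioxolan-2-yl)acetate at −78 °C. Enolate 11 is added to it to give the aldol adduct 2-geranyl-2-[1-hydroxy-2-(2-methyl-1,3-dioxolan-2-yl)ethyl]-5,5-dimethyl-4-prenylcyclopentan-1-one F2. Dess–Martin periodinane oxidises this to the ketal-protected diketone F3, and pyridinium tosylate in wet acetone frees the 2-acetoacetyl ketone F4. Two equivalents of LiTMP convert it into the dianion, which closes ring A by the same aldol to give 13. The same two bonds are formed, at the cost of three more steps.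

**Step 1.** The most likely failures are insufficient enantioselection on the five-membered α-substituted enone and slow C-methylation of the magnesium enolate, which would leave protonated material. The fallback sets out from 1, replaces steps 1–3 and returns at 6; it uses an auxiliary-controlled conjugate addition. The allylphosphonamide trans-2-allyl-1,3-dimethyloctahydro-1,3,2-benzodiazaphosphole 2-oxide F5 is made from allylphosphonic dichloride and trans-N,N'-dimethylcyclohexane-1,2-diamine (the diamine enantiomer is chosen to deliver the 3S adduct). It is lithiated with n-BuLi and added to 1 through its γ-carbon, and the enolate is methylated with iodomethane to give the vinylphosphonamide ketone F6. Ozonolysis with Me2S work-up gives (S)-2-(2,2-dimethyl-3-oxocyclopentyl)acetaldehyde F7. A Wittig reaction with isopropylidenetriphenylphosphorane, selective for the aldehyde over the neopentylic ketone, gives 6.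

**Step 6.** The most likely failures are retro-aldol opening of ring A in methanolic KOH before the shift, and stalling at ylide 14 without migration. The fallback sets out from 13 and returns at 15; it places an ordinary leaving group on C1 and triggers a halohydrin-type semipinacol shift. The trianion of 13 (LDA, 3.3 equiv; alkoxide, diketonate and the C1 carbanion, C1 being the only γ-carbon that bears hydrogen) is brominated with 1,2-dibromotetrachloroethane to give the 1-bromo hydroxy dione F8 as C1 epimers. Treatment with i-PrMgCl (THF, 0 °C → rt) forms the magnesium alkoxide, which expels bromide as C8 moves from C9 to C1, giving 15.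

**Step 8.** The most likely failures are slow alkylation of the bridgehead carbanion next to the gem-dimethyl carbon, with proton return or SN2' attack on the allylic bromide, and competing lithiation at C3. The fallback sets out from 16 and returns at 19. Organolithium 18 is trapped with iodine, a small electrophile, to give the bridgehead iodide F9. Radical allylation (allyltributylstannane, AIBN, benzene, 80 °C), which is free of the steric demands of SN2, gives the 1-allyl compound F10. Cross-metathesis with 2-methylbut-2-ene and the second-generation Grubbs catalyst converts allyl into prenyl and gives 19; the trisubstituted alkenes already present react far more slowly than the terminal one.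

**Step 11.** The most likely failure is slow combination of the hindered vinyllithium 23 with the hindered acid chloride, so that proton return on warming gives back 19. The fallback sets out from 19 and returns at 24; it uses addition to an aldehyde followed by oxidation. 3,4-Bis(tert-butyldimethylsilyloxy)benzaldehyde F11 is made by silylation of 3,4-dihydroxybenzaldehyde. It reacts with 23 at −78 °C to give the secondary carbinol F12 as a mixture of carbinol epimers, which Dess–Martin periodinane oxidises to 24.

## Further compounds

F1 | step 5 | 2-(2-methyl-1,3-dioxolan-2-yl)acetaldehyde | CC1(CC=O)OCCO1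
F2 | step 5 | 2-geranyl-2-[1-hydroxy-2-(2-methyl-1,3-dioxolan-2-yl)ethyl]-5,5-dimethyl-4-prenylcyclopentan-1-one (carbinol epimers) | CC(C)=CCC/C(C)=C/C[C@@]1(C(O)CC2(C)OCCO2)C[C@@H](CC=C(C)C)C(C)(C)C1=O
F3 | step 5 | 2-geranyl-5,5-dimethyl-2-[(2-methyl-1,3-dioxolan-2-yl)acetyl]-4-prenylcyclopentan-1-one | CC(C)=CCC/C(C)=C/C[C@@]1(C(=O)CC2(C)OCCO2)C[C@@H](CC=C(C)C)C(C)(C)C1=O
F4 | step 5 | 2-acetoacetyl-2-geranyl-5,5-dimethyl-4-prenylcyclopentan-1-one | CC(C)=CCC/C(C)=C/C[C@@]1(C(=O)CC(C)=O)C[C@@H](CC=C(C)C)C(C)(C)C1=O
F5 | step 1 | trans-2-allyl-1,3-dimethyloctahydro-1,3,2-benzodiazaphosphole 2-oxide (one enantiomer; auxiliary stereocentres left unspecified in the SMILES of F5 and F6) | C=CCP1(=O)N(C)C2CCCCC2N1C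
F6 | step 1 | (3S)-2,2-dimethyl-3-[(2E)-3-(trans-1,3-dimethyl-2-oxidooctahydro-1,3,2-benzodiazaphosphol-2-yl)prop-2-en-1-yl]cyclopentan-1-one | O=C1CC[C@@H](C/C=C/P2(=O)N(C)C3CCCCC3N2C)C1(C)C
F7 | step 1 | (S)-2-(2,2-dimethyl-3-oxocyclopentyl)acetaldehyde | O=C1CC[C@@H](CC=O)C1(C)C
F8 | step 6 | 1-bromo derivative of 13 (bromine on the ring A methylene next to the carbinol, C1 epimers) | CC(C)=CCC/C(C)=C/C[C@@]12C[C@@H](CC=C(C)C)C(C)(C)[C@]1(O)C(Br)C(=O)CC2=O
F9 | step 8 | 5-geranyl-1-iodo-2-methoxy-8,8-dimethyl-7-prenylbicyclo[3.3.1]non-2-ene-4,9-dione | CC(C)=CCC/C(C)=C/C[C@]12C[C@@H](CC=C(C)C)C(C)(C)[C@](I)(C(OC)=CC1=O)C2=O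
F10 | step 8 | 1-allyl-5-geranyl-2-methoxy-8,8-dimethyl-7-prenylbicyclo[3.3.1]non-2-ene-4,9-dione | CC(C)=CCC/C(C)=C/C[C@]12C[C@@H](CC=C(C)C)C(C)(C)[C@](CC=C)(C(OC)=CC1=O)C2=O
F11 | step 11 | 3,4-bis(tert-butyldimethylsilyloxy)benzaldehyde | O=Cc1ccc(O[Si](C)(C)C(C)(C)C)c(O[Si](C)(C)C(C)(C)C)c1
F12 | step 11 | 3-{[3,4-bis(tert-butyldimethylsilyloxy)phenyl](hydroxy)methyl}-5-geranyl-2-methoxy-8,8-dimethyl-1,7-diprenylbicyclo[3.3.1]non-2-ene-4,9-dione (carbinol epimers) | CC(C)=CCC/C(C)=C/C[C@]12C[C@@H](CC=C(C)C)C(C)(C)[C@](CC=C(C)C)(C(OC)=C(C(O)c3ccc(O[Si](C)(C)C(C)(C)C)c(O[Si](C)(C)C(C)(C)C)c3)C1=O)C2=O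
A1 | alternative 1 | bis(tert-butyldimethylsilyl) ether of the target | CC(C)=CCC/C(C)=C/C[C@]12C[C@@H](CC=C(C)C)C(C)(C)[C@](CC=C(C)C)(C(=O)C(C(=O)c3ccc(O[Si](C)(C)C(C)(C)C)c(O[Si](C)(C)C(C)(C)C)c3)=C1O)C2=O
A2 | alternative 1 | 5-geranyl-8,8-dimethyl-1,7-diprenyl-3-oxabicyclo[3.3.1]nonane-2,4,9-trione (bridged anhydride) | CC(C)=CCC/C(C)=C/C[C@]12C[C@@H](CC=C(C)C)C(C)(C)[C@](CC=C(C)C)(C(=O)OC1=O)C2=O
A3 | alternative 1 | 3,4-bis(tert-butyldimethylsilyloxy)acetophenone | CC(=O)c1ccc(O[Si](C)(C)C(C)(C)C)c(O[Si](C)(C)C(C)(C)C)c1
A4 | alternative 2 | 3-[3,4-bis(tert-butyldimethylsilyloxy)benzoyl]-7-exo-formyl-5-geranyl-2-methoxy-8,8-dimethyl-1-prenylbicyclo[3.3.1]non-2-ene-4,9-dione | CC(C)=CCC/C(C)=C/C[C@]12C[C@@H](C=O)C(C)(C)[C@](CC=C(C)C)(C(OC)=C(C(=O)c3ccc(O[Si](C)(C)C(C)(C)C)c(O[Si](C)(C)C(C)(C)C)c3)C1=O)C2=O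
A5 | alternative 2 | [3,4-bis(tert-butyldimethylsilyloxy)phenyl][3-geranyl-2,4-dihydroxy-6-methoxy-5-prenylphenyl]methanone | COc1c(CC=C(C)C)c(O)c(C/C=C(\C)CCC=C(C)C)c(O)c1C(=O)c1ccc(O[Si](C)(C)C(C)(C)C)c(O[Si](C)(C)C(C)(C)C)c1
A6 | alternative 2 | 2-(acetoxymethyl)-3-methylbut-2-enal | CC(C)=C(COC(C)=O)C=O
A7 | alternative 3 | 7-exo-formyl-8,8-dimethyl-1-prenylbicyclo[3.3.1]nonane-2,4,9-trione with hydrogen at C5 | O=C1[C@H]2C[C@@H](C=O)C(C)(C)[C@]1(CC=C(C)C)C(=O)CC2=O
A8 | alternative 3 | 3-methyl-3-[2,4,6-trioxo-1-prenylcyclohexyl]butanal | CC(C)=CCC1(C(C)(C)CC=O)C(=O)CC(=O)CC1=O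
A9 | alternative 3 | formaldehyde | C=O
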